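## Analysis of the target

Compound 13 has a geranyllinalool-type C20 skeleton: one cyclohexane ring (C1–C6) that carries at C4 an eleven-carbon chain (C1'–C11') with a 2'E,4'E-diene, a tertiary allylic alcohol at C6' and a remote trisubstituted alkene. There are four stereocentres: C1 (R), C2 (S) and C4 (S) on the ring and C6' (S) in the chain. On the ring, the C1 hydroxyl, the C2 bromine and the C4 chain lie on one face; in the chair, bromine, the C1 methyl and the chain are equatorial and the hydroxyl is axial. The C1–C2 unit is therefore a cis-bromohydrin with equatorial bromine. Anti addition to a C1=C2 alkene, or opening of its epoxide, gives the trans-diaxial isomer instead, and C2 is a neopentyl-like centre next to the fully substituted C1. C6' is six bonds from the ring, so no stereochemical relay is possible and it has to be brought in or set on its own. Sensitive groups are: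
- the C6' alcohol, tertiary and allylic to a diene, which ionises in acid;
- the cis-bromohydrin, which cannot close to an epoxide but ring-contracts with strong base or silver salts and loses bromine to hydride or radical reagents;
- the C1 hydroxyl, cis to C4, which can bridge to a cationic centre on the side chain.

The feature that invites the strategy is the ring array itself: equatorial Br at C2, 1,3-cis to the C4 substituent, a tertiary OH at C1 and an sp2 carbon (C2') on C4. This is the stereochemical signature of a ring closure between C3 and C4 in which an alkene opens a bromiranium ion spanning C2 and C3.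

## Retrosynthetic reasoning

**C3'–C4' (13 to 11 and 12).** The central single bond of the diene is cut so that the whole C4'–C11' segment, with the C6' stereocentre and its free hydroxyl, is the commercial terpene 12. The forward reaction is a Heck alkenylation of the vinyl group of 12 by alkenyl iodide 11. It has to form the 4'E alkene and leave the tertiary alcohol, the trisubstituted alkene and the bromohydrin alone. Cutting here rather than at C6' avoids an addition to a ketone with two similar alkyl arms, which could not set C6'.

**C2'=C3' (11 to 9 through 10).** The trisubstituted alkene is traced to methyl ketone 9 by a boron–Wittig olefination and a stereoretentive iododeboronation. This adds the single carbon C3' and fixes the 2'E geometry before the fragments are joined. The carbon next to the ketone is ring C4, which already sits in its more stable equatorial position.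

**C2' carbonyl (9 to 7 through 8).** The acetyl group is the ozonolysis product of an isopropenyl group. Compound 7 is thus a C10 monoterpenoid bromohydrin with all three ring stereocentres in place.

**Ring bond C3–C4 (7 to 3 through 4, 5 and 6), the key disconnection.** The ring is opened between C3 and C4 to the acyclic bromodiol 3. In the forward direction the primary alcohol becomes triflate 4, bromine participates to give bromiranium ion 5, and the alkene closes the ring to cation 6, which loses a proton. The cut is placed here because it is the only one that gives the cis-bromohydrin directly: the new C–C bond forms anti to the C–Br bond, so bromine ends up equatorial, and the chair places the new C4 substituent cis to it. No substitution at the hindered C2 of a ring is needed. The step mirrors the way a marine bromoperoxidase is presumed to close such rings from an acyclic terpenoid chain, but the bromiranium ion is made by ionisation, so no choice between alkenes arises. The forward reaction has to control three things: attack at the primary carbon of 5, the chair, and the fate of cation 6.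

**C2–Br and the C2/C3 stereodyad of 3 (3 to 2 to 1).** Bromodiol 3 comes from epoxy alcohol 2 by SN2 opening with bromide at C2, and 2 comes from the commodity alcohol 1 by Sharpless asymmetric epoxidation. The E geometry of 1 and the anti opening together give exactly the relative configuration that places methyl equatorial and hydroxyl axial once bromine is equatorial.

## Alternatives that were turned down

**Alternative 1:** the textbook route, ring from the chiral pool plus cross-coupling. The ring would come from (S)-limonene A1: epoxidation and hydrolysis give the trans-diaxial diol A2, and the forward key step is displacement of the axial C2 oxygen by bromide with inversion, followed by side-chain construction and a palladium coupling. It was turned down because C2 is flanked by the fully substituted C1, whose axial oxygen is anti-periplanar to the leaving group. Closure to epoxide A3, or elimination towards C3, should outrun intermolecular attack at a neopentyl-like centre. Any anti addition of electrophilic bromine and water to A1 gives the 2-epimer A4. C4 comes for free, but the one step that defines the target has no reliable solution, and protecting the tertiary alcohol adds steps without removing the steric problem.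

**Alternative 2:** methyl addition to an α-bromo ketone made from a prochiral ring. The disconnection is the C1–CH3 bond. The mirror-symmetric ketone A5 would be desymmetrised by an enantioselective α-bromination to the cis-bromo ketone A6, and a methyl nucleophile would then add anti to bromine, the classical entry to cis-halohydrins. It was turned down because bromination of the enol or enamine is stereoelectronically axial and gives the trans isomer A7, which leads to the C4-epimeric series. A6 is then reachable only by equilibrating a configurationally labile α-bromo ketone. Two selectivities, which α-carbon reacts and which carbonyl face is attacked, rest on no element of the substrate. The alkenyl arm on A5 would also have to be built first, so the step count is no lower.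

**Alternative 3:** the literal biomimetic cyclisation of the whole C20 chain. The tetraene diol A8 would be treated with an electrophilic bromine source so that a bromonium ion at the terminal vinyl group is captured by the C6–C7 alkene and the cation loses a proton into the diene. It was turned down because bromine transfer reagents choose the two electron-rich trisubstituted alkenes of A8 long before the monosubstituted vinyl group. The tertiary allylic alcohols and the homoallylic cation also offer hydride shift and ether formation, and A8, with two remote stereocentres and a skipped diene, is no easier to make than 13. The chosen route keeps this bond formation but runs it on a C10 fragment and generates the bromiranium ion by ionisation.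

Key step: step 3

Assumption: (S)-(+)-linalool 12 is taken as commercially available in high enantiomeric purity, and D-(−)-diethyl tartrate as the commercial unnatural enantiomer.

## Route

Step 1
Reactants: 1 geraniol, (2E)-3,7-dimethylocta-2,6-dien-1-ol
Product: 2 [(2R,3R)-3-methyl-3-(4-methylpent-3-en-1-yl)oxiran-2-yl]methanol
Conditions: Ti(OiPr)4 (5 mol%), D-(−)-diethyl tartrate (7 mol%), t-BuOOH, 4 Å MS, CH2Cl2, −20 °C
Reagents that add atoms: tert-butyl hydroperoxide, CC(C)(C)OO
Why: Sharpless asymmetric epoxidation is directed by the allylic alcohol, so the C6–C7 alkene should stay untouched; the D-tartrate should deliver oxygen to the face that gives the (2R,3R) epoxide, which fixes the future ring C1 and, after one inversion, C2.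

Step 2
Reactants: 2 [(2R,3R)-3-methyl-3-(4-methylpent-3-en-1-yl)oxiran-2-yl]methanol
Product: 3 (2S,3R)-2-bromo-3,7-dimethyloct-6-ene-1,3-diol
Conditions: NaBr, B(OMe)3, AcOH, DMF, 50 °C; neutral aqueous work-up
Reagents that add atoms: sodium bromide, [Na+].[Br-]
Why: This is the borate-tethered C2-selective SN2 opening of a 2,3-epoxy alcohol by halide: bromide is delivered within a boron ate complex held on the C1 oxygen, and the fully substituted C3 is not ionised by this weak Lewis acid. Clean inversion at C2 should give (2S) with C3 untouched; base is avoided because it would close 3 back to 2.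

Step 3
Reactants: 3 (2S,3R)-2-bromo-3,7-dimethyloct-6-ene-1,3-diol
Product: 7 (1R,2S,4S)-2-bromo-1-methyl-4-(prop-1-en-2-yl)cyclohexan-1-ol, via primary triflate 4 (not isolated), via bromiranium triflate 5 (not isolated), via tertiary cation 6 (not isolated)
Conditions: Tf2O (1.05 equiv), 2,6-di-tert-butyl-4-methylpyridine (2.5 equiv), CH2Cl2, −78 °C, then −78 to −20 °C
Reagents that add atoms: none
Why: The primary hydroxyl of 3 should be triflated selectively (the tertiary one is far slower at −78 °C); on warming, the C2 bromine displaces triflate from the back to give bromiranium ion 5, which the C6–C7 alkene opens at the unhindered CH2 terminus, anti to bromine, through a chair. The closest known reaction types are the solvolytic π-cyclisation of primary sulfonates with a 5,6-double bond and the bromonium-initiated cation–olefin cyclisation in which the bromiranium ion is generated by ionisation of a β-bromo alcohol derivative instead of by bromine transfer. The six-membered ring closes endo with respect to the bromiranium ring (both of its carbons end up in the carbocycle) and exo with respect to the alkene. Because the new C–C bond must be anti-periplanar to the C–Br bond, bromine is equatorial in the chair; the fixed (2S,3R) configuration then places the methyl group equatorial and the hydroxyl axial. The only new stereocentre, ring C4, is set by the equatorial position of the attacking alkene in that chair, which gives the all-cis 1,2,4-array. Selectivity for the six-membered ring rests on attack at the primary carbon of 5 and not at the secondary carbon, which is flanked by the quaternary carbinol and deactivated by its oxygen. Cation 6 should be deprotonated at a methyl group by the hindered pyridine to give the isopropenyl group; this has to be faster than loss of the ring methine proton and than capture by the axial hydroxyl, which would need a boat.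

Step 4
Reactants: 7 (1R,2S,4S)-2-bromo-1-methyl-4-(prop-1-en-2-yl)cyclohexan-1-ol
Product: 9 1-[(1S,3S,4R)-3-bromo-4-hydroxy-4-methylcyclohexyl]ethan-1-one, via secondary ozonide 8 (not isolated)
Conditions: O3, CH2Cl2, −78 °C; then Me2S, −78 °C to rt
Reagents that add atoms: ozone, [O-][O+]=O
Why: Ozonolysis with reductive work-up cleaves the only alkene, and the bromohydrin is inert to ozone and to the sulfide. The acetyl-bearing carbon is equatorial, the more stable epimer, so enolisation cannot erode it.

Step 5
Reactants: 9 1-[(1S,3S,4R)-3-bromo-4-hydroxy-4-methylcyclohexyl]ethan-1-one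
Product: 10 (1R,2S,4S)-2-bromo-1-methyl-4-[(1E)-1-(4,4,5,5-tetramethyl-1,3,2-dioxaborolan-2-yl)prop-1-en-2-yl]cyclohexan-1-ol
Conditions: CH2(Bpin)2 (2.5 equiv), LiTMP (2.5 equiv), THF, 0 °C; then 9, −78 °C to rt
Reagents that add atoms: bis(4,4,5,5-tetramethyl-1,3,2-dioxaborolan-2-yl)methane, CC1(C)OB(CB2OC(C)(C)C(C)(C)O2)OC1(C)C
Why: Boron–Wittig olefination: the lithiated bis-boronate adds to the ketone and syn B–O elimination gives the alkenyl boronate. The E isomer should prevail because the boryl group is placed anti to the branched cyclohexyl substituent; the excess reagent absorbs the proton of the tertiary alcohol.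

Step 6
Reactants: 10 (1R,2S,4S)-2-bromo-1-methyl-4-[(1E)-1-(4,4,5,5-tetramethyl-1,3,2-dioxaborolan-2-yl)prop-1-en-2-yl]cyclohexan-1-ol
Product: 11 (1R,2S,4S)-2-bromo-4-[(1E)-1-iodoprop-1-en-2-yl]-1-methylcyclohexan-1-ol
Conditions: NaOH (3 M aq.), I2, THF, 0 °C, 30 min
Reagents that add atoms: iodine, I-I
Why: Iododeboronation of an alkenyl boronate through its hydroxide ate complex is a reaction type that proceeds with retention of alkene geometry, so the E iodide should result. The short, cold exposure to hydroxide should spare the cis-bromohydrin, which cannot close to an epoxide.

Step 7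
Reactants: 11 (1R,2S,4S)-2-bromo-4-[(1E)-1-iodoprop-1-en-2-yl]-1-methylcyclohexan-1-ol; 12 (S)-linalool, (3S)-3,7-dimethylocta-1,6-dien-3-ol
Product: 13 (1R,2S,4S)-2-bromo-4-[(2E,4E,6S)-6-hydroxy-6,10-dimethylundeca-2,4,9-trien-2-yl]-1-methylcyclohexan-1-ol
Conditions: 12 (3 equiv), Pd(OAc)2 (10 mol%), Bu4NCl, K2CO3, DMF, 50 °C
Reagents that add atoms: none
Why: Mizoroki–Heck reaction under ligand-free phase-transfer conditions: the alkenyl palladium species adds to the terminal carbon of the vinyl group of unprotected 12. β-Hydride elimination can only occur towards C4' because C6' bears no hydrogen, so the 4'E alkene should form without carbonyl formation. The trisubstituted alkene of 12 and the secondary bromide are poor partners for palladium, and the C6' stereocentre is not touched.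

## Compound list

1 | geraniol, (2E)-3,7-dimethylocta-2,6-dien-1-ol | CC(C)=CCC/C(C)=C/CO | starting material
2 | [(2R,3R)-3-methyl-3-(4-methylpent-3-en-1-yl)oxiran-2-yl]methanol | OC[C@H]1O[C@]1(C)CCC=C(C)C | intermediate
3 | (2S,3R)-2-bromo-3,7-dimethyloct-6-ene-1,3-diol | OC[C@H](Br)[C@](C)(O)CCC=C(C)C | intermediate
4 | (2S,3R)-2-bromo-3-hydroxy-3,7-dimethyloct-6-en-1-yl trifluoromethanesulfonate (formed in the flask) | O=S(=O)(OC[C@H](Br)[C@](C)(O)CCC=C(C)C)C(F)(F)F | intermediate
5 | (2R)-2-[(2R)-2-hydroxy-6-methylhept-5-en-2-yl]bromiranium trifluoromethanesulfonate (formed in the flask) | C1[Br+][C@@H]1[C@](C)(O)CCC=C(C)C.[O-]S(=O)(=O)C(F)(F)F | intermediate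
6 | 2-[(1S,3S,4R)-3-bromo-4-hydroxy-4-methylcyclohexyl]propan-2-ylium trifluoromethanesulfonate (formed in the flask) | C[C+](C)[C@H]1CC[C@@](C)(O)[C@@H](Br)C1.[O-]S(=O)(=O)C(F)(F)F | intermediate
7 | (1R,2S,4S)-2-bromo-1-methyl-4-(prop-1-en-2-yl)cyclohexan-1-ol | CC(=C)[C@H]1CC[C@@](C)(O)[C@@H](Br)C1 | intermediate
8 | (1R,2S,4S)-2-bromo-1-methyl-4-(3-methyl-1,2,4-trioxolan-3-yl)cyclohexan-1-ol (formed in the flask; both epimers at the trioxolane carbon) | CC1(OOCO1)[C@H]1CC[C@@](C)(O)[C@@H](Br)C1 | intermediate
9 | 1-[(1S,3S,4R)-3-bromo-4-hydroxy-4-methylcyclohexyl]ethan-1-one | CC(=O)[C@H]1CC[C@@](C)(O)[C@@H](Br)C1 | intermediate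
10 | (1R,2S,4S)-2-bromo-1-methyl-4-[(1E)-1-(4,4,5,5-tetramethyl-1,3,2-dioxaborolan-2-yl)prop-1-en-2-yl]cyclohexan-1-ol | C/C(=C\B1OC(C)(C)C(C)(C)O1)[C@H]1CC[C@@](C)(O)[C@@H](Br)C1 | intermediate
11 | (1R,2S,4S)-2-bromo-4-[(1E)-1-iodoprop-1-en-2-yl]-1-methylcyclohexan-1-ol | C/C(=C\I)[C@H]1CC[C@@](C)(O)[C@@H](Br)C1 | intermediate
12 | (S)-linalool, (3S)-3,7-dimethylocta-1,6-dien-3-ol | CC(C)=CCC[C@](C)(O)C=C | starting material
13 | (1R,2S,4S)-2-bromo-4-[(2E,4E,6S)-6-hydroxy-6,10-dimethylundeca-2,4,9-trien-2-yl]-1-methylcyclohexan-1-ol | CC(C)=CCC[C@](C)(O)/C=C/C=C(\C)[C@H]1CC[C@@](C)(O)[C@@H](Br)C1 | target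

## Step count and least certain steps

Total step count: 7. Longest linear sequence: 7 steps (1 to 13); 12 enters in the last step. No protecting group is used.

**Step 3 (key step).** The most likely failure is loss of control over cation 6. Deprotonation towards the ring, a 1,2-hydride shift from ring C4, or bridging by the axial C1 hydroxyl would all compete with the wanted loss of a methyl proton, because nothing but the hindered base distinguishes these paths. Oxygen participation at the bromiranium stage is a second, smaller risk. The fallback changes the terminating group so that the cation is never free. It sets out from 2 and returns at 7.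
- Ozonolysis of 2 (O3, then Me2S) should give the epoxy aldehyde 4-[(2R,3R)-3-(hydroxymethyl)-2-methyloxiran-2-yl]butanal F1.
- Wittig reaction of F1 with the ylide made from [1-methyl-2-(trimethylsilyl)ethyl]triphenylphosphonium iodide and n-BuLi should give the allylsilane [(2R,3R)-3-methyl-3-[4-methyl-5-(trimethylsilyl)pent-3-en-1-yl]oxiran-2-yl]methanol F2; its alkene geometry is of no consequence.
- Bromide opening as in step 2 should give (2S,3R)-2-bromo-3,7-dimethyl-8-(trimethylsilyl)oct-6-ene-1,3-diol F3.
- Under the conditions of step 3 the β-silyl cation from F3 should lose the silyl group at once and give only the isopropenyl compound 7.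

**Step 2.** The most likely failure is erosion of regioselectivity: partial ionisation at the tertiary C3 would put bromide there, and any basic contact would reclose the product to 2. The fallback sets out from 1 and returns at 3. It builds the C2–Br bond by electrophilic bromination instead of epoxide opening. Catalytic enantioselective bromochlorination of the allylic alcohol (N-bromosuccinimide, ClTi(OiPr)3 and a chiral tridentate Schiff base ligand) should give (2S,3R)-2-bromo-3-chloro-3,7-dimethyloct-6-en-1-ol F4. Silver-assisted hydrolysis of its tertiary chloride (AgOTf, aqueous acetone) should then proceed with participation of the C2 bromine and therefore with retention at C3, giving 3.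

**Step 5.** The most likely failure is enolisation of the hindered methyl ketone by the basic reagent, together with an E/Z ratio that depends only on a steric bias; the lithium alkoxide of the cis-bromohydrin could also trigger ring contraction on warming. The fallback sets out from 9 and returns at 11, and it makes the alkene by a stereospecific syn carbometalation. Ketone 9 is converted in one flask (LDA, then ClP(O)(OEt)2, then LDA) into the alkyne (1R,2S,4S)-2-bromo-4-ethynyl-1-methylcyclohexan-1-ol F5. Zirconium-catalysed methylalumination (Me3Al, Cp2ZrCl2) with iodine quench should then give 11 directly.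

**Step 7.** The most likely failure is slow insertion of the hindered trisubstituted alkenyl palladium species into the alkene next to a quaternary carbinol. This would leave time for homocoupling, migration of the double bonds or oxidative addition of zerovalent palladium into the C–Br bond. The fallback sets out from 1, joins 11 and returns at 13. It replaces the alkene partner by a preformed alkenyl metal.
- Epoxidation of 1 with Ti(OiPr)4, L-(+)-diethyl tartrate and t-BuOOH should give [(2S,3S)-3-methyl-3-(4-methylpent-3-en-1-yl)oxiran-2-yl]methanol F6.
- PPh3 and CCl4 should convert it into (2S,3R)-3-(chloromethyl)-2-methyl-2-(4-methylpent-3-en-1-yl)oxirane F7.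
- n-BuLi (3 equiv) should open and eliminate F7 to the propargylic alcohol (3S)-3,7-dimethyloct-6-en-1-yn-3-ol F8.
- Hydrostannation (Bu3SnH, PdCl2(PPh3)2) should give (1E,3S)-3,7-dimethyl-1-(tributylstannyl)octa-1,6-dien-3-ol F9.
- Stille coupling of F9 with 11 (Pd2(dba)3, AsPh3, DMF) should give 13 under neutral conditions.

## Further compounds

F1 | step 3 | 4-[(2R,3R)-3-(hydroxymethyl)-2-methyloxiran-2-yl]butanal | OC[C@H]1O[C@]1(C)CCC=O
F2 | step 3 | [(2R,3R)-3-methyl-3-[4-methyl-5-(trimethylsilyl)pent-3-en-1-yl]oxiran-2-yl]methanol | OC[C@H]1O[C@]1(C)CCC=C(C)C[Si](C)(C)C
F3 | step 3 | (2S,3R)-2-bromo-3,7-dimethyl-8-(trimethylsilyl)oct-6-ene-1,3-diol | OC[C@H](Br)[C@](C)(O)CCC=C(C)C[Si](C)(C)C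
F4 | step 2 | (2S,3R)-2-bromo-3-chloro-3,7-dimethyloct-6-en-1-ol | OC[C@H](Br)[C@](C)(Cl)CCC=C(C)C
F5 | step 5 | (1R,2S,4S)-2-bromo-4-ethynyl-1-methylcyclohexan-1-ol | C#C[C@H]1CC[C@@](C)(O)[C@@H](Br)C1
F6 | step 7 | [(2S,3S)-3-methyl-3-(4-methylpent-3-en-1-yl)oxiran-2-yl]methanol | OC[C@@H]1O[C@@]1(C)CCC=C(C)C
F7 | step 7 | (2S,3R)-3-(chloromethyl)-2-methyl-2-(4-methylpent-3-en-1-yl)oxirane | ClC[C@@H]1O[C@@]1(C)CCC=C(C)C
F8 | step 7 | (3S)-3,7-dimethyloct-6-en-1-yn-3-ol | CC(C)=CCC[C@](C)(O)C#C
F9 | step 7 | (1E,3S)-3,7-dimethyl-1-(tributylstannyl)octa-1,6-dien-3-ol | CC(C)=CCC[C@](C)(O)/C=C/[Sn](CCCC)(CCCC)CCCC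
A1 | alternative 1 | (4S)-1-methyl-4-(prop-1-en-2-yl)cyclohex-1-ene, (S)-limonene | CC1=CC[C@H](CC1)C(C)=C
A2 | alternative 1 | (1R,2R,4S)-1-methyl-4-(prop-1-en-2-yl)cyclohexane-1,2-diol | CC(=C)[C@H]1CC[C@@](C)(O)[C@H](O)C1
A3 | alternative 1 | (1R,4S,6S)-1-methyl-4-(prop-1-en-2-yl)-7-oxabicyclo[4.1.0]heptane | CC(=C)[C@H]1CC[C@@]2(C)O[C@H]2C1
A4 | alternative 1 | (1R,2R,4S)-2-bromo-1-methyl-4-(prop-1-en-2-yl)cyclohexan-1-ol | CC(=C)[C@H]1CC[C@@](C)(O)[C@H](Br)C1
A5 | alternative 2 | 4-(prop-1-en-2-yl)cyclohexan-1-one | CC(=C)C1CCC(=O)CC1
A6 | alternative 2 | (2S,4S)-2-bromo-4-(prop-1-en-2-yl)cyclohexan-1-one | CC(=C)[C@H]1CCC(=O)[C@@H](Br)C1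
A7 | alternative 2 | (2R,4S)-2-bromo-4-(prop-1-en-2-yl)cyclohexan-1-one | CC(=C)[C@H]1CCC(=O)[C@H](Br)C1
A8 | alternative 3 | (3R,6E,9E,11S)-3,7,11,15-tetramethylhexadeca-1,6,9,14-tetraene-3,11-diol | C=C[C@](C)(O)CC/C=C(\C)C/C=C/[C@@](C)(O)CCC=C(C)C
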